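Remark on the chemistry: 7, 12, 13 and 14 each hold one stereocenter, are made and used as racemates, and lose that stereocenter later (7 by dehydrogenation in step 5, the carbinol carbon of 12 to 14 by oxidation in step 10); the target has none.

Remark on the chemistry: in the gold step the carbonyl oxygen of the tert-butyl ester becomes O1'' and the alkoxy oxygen becomes the C2'' carbonyl oxygen once the tert-butyl group has left. The only competing closure is 5-exo attack of this same ester oxygen on the alkyne carbon next to the ketone, because the ketone oxygen is too close to the alkyne to close a five- or six-membered ring.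

## Structural features

The target is a chain of four rings. A 7-hydroxy-5-methylchromone (benzo ring A fused to 4-pyranone ring B, unprimed numbers) is bonded through C2 to C1' of a resorcinol ring C (primed numbers), and a 4-hydroxy-2-pyranone ring D (doubly primed numbers) hangs from C6' through one CH2 group bonded to C6''. There is no stereocenter and no double bond of defined geometry, so no stereocenters stand next to each other; the C2-C1' bond is crowded by the 2'-oxygen and the 6'-CH2 group, but no axis is defined. The fragile parts are ring D (a lactone and vinylogous acid that hydroxide or strong nucleophiles open), C2 of ring B (a Michael acceptor at which strong base opens the ring), the CH2 between rings C and D (acidified by both rings) and four acidic OH groups. Rings A and C are both resorcinols with a one-carbon group ortho to the point of attachment, which points to an acetophenone and a benzaldehyde as their sources. The real difficulty is the carbon substituent at C6' with ring D behind it: the handle at C6' must be told apart from the C5 methyl group of ring A, and ring D must be built one carbon away from a hindered aryl position without a free poly-beta-carbonyl chain that could aldolise onto ring C or ring B. The key step uses the fact that C6'' is both the carbon bonded to the ring oxygen O1'' and the only carbon of ring D with a carbon substituent, so C5'' and C6'' can be the two carbons of an alkyne, C4'' a ketone and C2'' a tert-butyl ester, and ring D closes by forming the single bond O1''-C6''.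

## Logic of the disconnections

17 to 16: the three aryl O-CH3 bonds are cut. The phenols cannot be carried free through base, copper and oxidant, whereas the pyranone OH appears only in the step before and needs no protection. The gain is that every earlier intermediate is neutral. The demand is one final ether cleavage that removes three methyl groups, one of them on the electron-poor ring A, without opening ring D or ring B.

16 to 15: the O1''-C6'' bond is cut. C6'' carries both the ring oxygen and the only side chain, so ring D unravels to an open chain in which C5''-C6'' is an alkyne, C4'' a ketone and C2'' a tert-butyl ester. The gain is that a heterocycle with a fixed oxidation pattern becomes an acyclic chain with no stereocenter. The demand is a 6-endo closure without base, since the CH2 between ring C and the ynone is acidic.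

15 to 14: the C4'' ketone is traced back to a secondary alcohol. The ynone is what acidifies the neighbouring CH2, so it is made only one step before it is consumed. The gain is a robust propargylic alcohol as the coupling product. The demand is an oxidation that is neutral and stops at the ketone.

14 to 9 and 13: the bond between the benzylic CH2 and the alkyne carbon is cut. It is the one C-C bond that separates the finished flavone from the whole five-carbon chain of ring D. Cutting here avoids an arylacetaldehyde, a terminal aryl-CH2-alkyne, any hydride reduction beside ring B and any acetylide acylation with an enolisable acid chloride. The gain is a convergent union of two pieces of very different size. The demand is an sp3-sp coupling at a hindered benzylic halide under weak base, without propargyl-to-allene isomerisation.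

13 to 12 to 10 and 11: the C-Si bond and then the C2-C3 bond of the pentynoate are cut (aldol). The gain is two commercial fragments. The demand is clean 1,2-addition of an ester enolate to an ynal; the silyl cap keeps the alkyne terminus out of the reaction.

9 to 8: the C-Br bond is traced back to a benzylic C-OCH3 bond. A benzylic halide would not survive the hydroxide and hot iodine/DMSO used for ring B, whereas a methyl ether does, and it marks C6' as different from the C5 methyl of ring A. The demand is selective cleavage of the benzylic ether beside three aryl ethers.

8 to 6 (through 7): the O1-C2 bond of ring B is cut and two hydrogens are added. The gain is that ring B comes from an open enone. The demand is an oxidative cyclisation that closes the six-membered ring and not the five-membered aurone.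

6 to 3 and 5: the enone C=C bond (future C2-C3 of ring B) is cut by aldol condensation. The gain is two benzene building blocks of similar size, each carrying its full substitution pattern. The demand is a condensation between a hindered, electron-rich aldehyde and a hindered ketone.

3 to 2 to 1: the aryl-CHO bond and then the benzylic O-CH3 bond are cut. 2 is symmetric, so the two positions ortho to the side chain are equivalent. The demand is formylation there and not between the two methoxy groups.

5 to 4: the O-CH3 bond at the 4-oxygen is cut. The demand is monoalkylation, which the hydrogen bond between the 2-OH and the ketone secures.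

## Other disconnections considered

Alternative 1: The cut runs across ring D at C5''-C6'' and O1''-C2''. Forward, the aldehyde A1 and the silyloxydiene A2 would combine under a boron trifluoride catalyst by aldol addition and lactonisation (formally a hetero-Diels-Alder reaction) to the racemic dihydropyranone A3, which must then lose two hydrogens across C5''-C6''.
- In its favour: two ring bonds are made in one step against one in the chosen plan, so on bonds per step it is the better. It needs no alkyne and no gold, and A2 delivers C2'' to C5'' with the right oxygen pattern.
- Against it here: A3 is at the wrong oxidation level and has a C6'' stereocenter that the target lacks. Dehydrogenating a 6-alkyl-5,6-dihydro-4-methoxy-2-pyranone is slow with quinone oxidants, and halogenation-elimination would compete at the CH2 between rings C and D and on ring C. A1 is an enolisable arylacetaldehyde that a Lewis acid can aldolise, and making it needs a reduction or oxidative cleavage beside ring B. The 4''-methyl ether adds a fourth ether to the final cleavage.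
- Comparison: on structure the two plans are equal, since both disconnect ring D and leave the flavone intact. On mechanism the ring-forming event is equally well founded, but the chosen plan gives the pyranone oxidation level directly and passes no stereocenter. On step economy Alternative 1 is at best equal up to ring D and one to two steps longer after it.

Alternative 2: The cut is the C6-C7 bond of ring A. Forward, the acid A4 heated with acetic anhydride and an acetate base would give the ketene A5, conjugated with the C4a=C8a bond of ring B and the isopropenyl group; six-electron electrocyclisation and enolisation give a phenol that is trapped as the acetate A6.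
- In its favour: benzannulation of dienylketenes is dependable, and the positions of the C5 methyl and the C7 oxygen are fixed by the substrate. The 7-oxygen emerges as an acetate, which is easier to remove than the 7-methyl ether of 16; on that point it is the better.
- Against it here: ring A is the one part that needs no construction, since 4 supplies it complete. A4 must already carry rings B, C and D, so ring D, the real problem, still has to be solved earlier by another method. A4 is a vinylogous beta-keto acid that may decarboxylate on heating, and the acidic CH2 beside ring D must survive hot anhydride and acetate.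
- Comparison: both key steps close one ring and create no stereocenter, so on structure they are equal. The electrocyclisation is the equal of the gold cyclisation in reliability, or better. Step economy is clearly worse: the way to A4 is long and linear, and the endgame removes an acetate and four methyl ethers.

Alternative 3: The cut is the C1'-C6' bond of ring C. Forward, under mild base the CH2 on C2 of ring B in the polyketone A7 would add to the C6' ketone; loss of water and enolisation of the C2' and C4' ketones give ring C of A8 with both OH groups free.
- In its favour: it follows the likely biosynthesis. Ring C arrives unprotected, so only the 7-methyl ether remains; in protecting-group economy it is the better. It joins two heterocyclic halves late, so in convergence it is at least the equal, and it uses no metal.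
- Against it here: A7 is a free 2,4,6-triketone flanked by two activated CH2 groups of similar acidity. Aldol addition of the CH2 beside ring D onto the C2' ketone would give the constitutional isomer A9, in which ring D sits directly on the benzene ring and the chromone is joined through CH2. Hemiketal and lactone formation compete, and assembling A7 needs polyanion chemistry on both heterocycles.
- Comparison: forming and aromatising a carbocycle in one step is a larger structural gain than closing ring D, so there the alternative is the better. Its regiocontrol rests on a small difference in acidity, whereas ring size and ynone polarisation leave the chosen plan one sensible closure, so there the chosen plan is the better. Step economy would be equal or better only if A7 could be reached in few steps, which is the unsolved part.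

Key step: step 11

## Route

Step 1
Reactants: 1 (3,5-dimethoxyphenyl)methanol
Product: 2 1,3-dimethoxy-5-(methoxymethyl)benzene
Conditions: NaH, MeI, THF, 0 °C to rt
Reagents that add atoms: iodomethane, CI
Why: Williamson ether synthesis on a primary benzylic alkoxide; the methyl ether is chosen because it survives hydroxide and hot iodine/DMSO in steps 4 and 5 and can later be exchanged for bromide.

Step 2
Reactants: 2 1,3-dimethoxy-5-(methoxymethyl)benzene
Product: 3 2,4-dimethoxy-6-(methoxymethyl)benzaldehyde
Conditions: POCl3, DMF, 0 to 70 °C; then ice-water
Reagents that add atoms: N,N-dimethylformamide, CN(C)C=O; water, O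
Why: Vilsmeier-Haack formylation of a resorcinol dimethyl ether; the position para to one methoxy group and ortho to the other should react in preference to the position between the two methoxy groups, and the symmetry of 2 makes the two such positions identical.

Step 3
Reactants: 4 1-(2,4-dihydroxy-6-methylphenyl)ethanone
Product: 5 1-(2-hydroxy-4-methoxy-6-methylphenyl)ethanone
Conditions: MeI (1.05 equiv), K2CO3 (1.1 equiv), acetone, 40 °C
Reagents that add atoms: iodomethane, CI
Why: selective phenol O-alkylation; the 2-OH is hydrogen-bonded to the ketone and is less acidic and less nucleophilic, so one equivalent of alkylating agent should go to the 4-OH and leave the 2-OH free for ring B.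

Step 4
Reactants: 3 2,4-dimethoxy-6-(methoxymethyl)benzaldehyde; 5 1-(2-hydroxy-4-methoxy-6-methylphenyl)ethanone
Product: 6 (2E)-3-[2,4-dimethoxy-6-(methoxymethyl)phenyl]-1-(2-hydroxy-4-methoxy-6-methylphenyl)prop-2-en-1-one
Conditions: KOH (50 % aq), EtOH, rt, 48 h; then 1 M HCl
Reagents that add atoms: none
Why: Claisen-Schmidt condensation of a methyl ketone with a non-enolisable aldehyde; dehydration gives the more stable E enone, and any of the ring-closed flavanone 7 formed by oxa-Michael addition is carried along because step 5 passes through it.

Step 5
Reactants: 6 (2E)-3-[2,4-dimethoxy-6-(methoxymethyl)phenyl]-1-(2-hydroxy-4-methoxy-6-methylphenyl)prop-2-en-1-one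
Product: 8 2-[2,4-dimethoxy-6-(methoxymethyl)phenyl]-7-methoxy-5-methyl-4H-chromen-4-one, via racemic flavanone 7 (not isolated)
Conditions: I2 (10 mol %), DMSO, 130 °C
Reagents that add atoms: none
Why: iodine/DMSO oxidative cyclisation of a 2'-hydroxychalcone; 6-endo oxa-Michael addition gives 7, alpha-iodination and loss of HI introduce the C2=C3 bond and erase the stereocenter, and DMSO reoxidises HI to iodine.

Step 6
Reactants: 8 2-[2,4-dimethoxy-6-(methoxymethyl)phenyl]-7-methoxy-5-methyl-4H-chromen-4-one
Product: 9 2-[2-(bromomethyl)-4,6-dimethoxyphenyl]-7-methoxy-5-methyl-4H-chromen-4-one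
Conditions: HBr (33 % in AcOH), CH2Cl2, 0 °C to rt
Reagents that add atoms: hydrogen bromide, Br
Why: acidolytic cleavage of a benzylic methyl ether; bromide displaces the protonated ether at the benzylic carbon, aryl methyl ethers need far harsher conditions, and any benzylic alcohol or acetate formed on the way converges on the same bromide in excess HBr.

Step 7
Reactants: 10 tert-butyl acetate; 11 3-(trimethylsilyl)prop-2-ynal
Product: 12 racemic tert-butyl 3-hydroxy-5-(trimethylsilyl)pent-4-ynoate
Conditions: LiN(iPr)2, THF, -78 °C; then 11, -78 °C; aq NH4Cl
Reagents that add atoms: none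
Why: aldol addition of the preformed lithium enolate of 10 to a non-enolisable ynal, which at -78 °C should be 1,2-selective; the new carbinol stereocenter is formed without control and is removed by oxidation in step 10.

Step 8
Reactants: 12 racemic tert-butyl 3-hydroxy-5-(trimethylsilyl)pent-4-ynoate
Product: 13 racemic tert-butyl 3-hydroxypent-4-ynoate
Conditions: K2CO3 (0.2 equiv), MeOH, 0 °C
Reagents that add atoms: none
Why: base-catalysed methanolysis of the alkynyl C-Si bond; the tert-butyl ester resists transesterification and the low temperature suppresses retro-aldol cleavage.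

Step 9
Reactants: 9 2-[2-(bromomethyl)-4,6-dimethoxyphenyl]-7-methoxy-5-methyl-4H-chromen-4-one; 13 racemic tert-butyl 3-hydroxypent-4-ynoate
Product: 14 racemic tert-butyl 6-[3,5-dimethoxy-2-(7-methoxy-5-methyl-4-oxo-4H-chromen-2-yl)phenyl]-3-hydroxyhex-4-ynoate
Conditions: CuI (20 mol %), Cs2CO3 (1.5 equiv), MeCN, rt, under argon
Reagents that add atoms: none
Why: copper-mediated benzylation of a terminal alkyne (sp3-sp coupling through a monovalent copper acetylide); the coupling is run at the alcohol oxidation level, where the aryl-CH2-alkyne unit is not acidified by a ketone, and carbonate at rt should leave ring B, the free OH and the ester alone.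

Step 10
Reactants: 14 racemic tert-butyl 6-[3,5-dimethoxy-2-(7-methoxy-5-methyl-4-oxo-4H-chromen-2-yl)phenyl]-3-hydroxyhex-4-ynoate
Product: 15 tert-butyl 6-[3,5-dimethoxy-2-(7-methoxy-5-methyl-4-oxo-4H-chromen-2-yl)phenyl]-3-oxohex-4-ynoate
Conditions: Dess-Martin periodinane (1.2 equiv), CH2Cl2, 0 °C to rt
Reagents that add atoms: none
Why: Dess-Martin oxidation of a secondary propargylic alcohol to the ynone; the medium is weakly acidic and free of base, so the now acidic aryl-CH2-ynone unit should not isomerise to the allenone, and the stereocenter disappears.

Step 11
Reactants: 15 tert-butyl 6-[3,5-dimethoxy-2-(7-methoxy-5-methyl-4-oxo-4H-chromen-2-yl)phenyl]-3-oxohex-4-ynoate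
Product: 16 2-{2-[(4-hydroxy-2-oxo-2H-pyran-6-yl)methyl]-4,6-dimethoxyphenyl}-7-methoxy-5-methyl-4H-chromen-4-one
Conditions: Ph3PAuNTf2 (5 mol %), MeNO2/AcOH (4:1), rt
Reagents that add atoms: none
Why: The cationic monovalent gold complex binds the alkyne of 15 as a pi-acid, and conjugation with the ketone puts the positive charge on the alkyne carbon that carries the benzylic CH2, the future C6''. The carbonyl oxygen of the tert-butyl ester adds to that carbon anti to gold, giving a cyclic oxocarbenium ion with a vinyl-gold bond at C5''; loss of the tert-butyl group as 2-methylpropene and protodeauration by AcOH release the 2-pyranone, whose C4'' oxygen rests as the 4-hydroxy tautomer. The closest known reaction type is the gold-catalysed cycloisomerisation of tert-butyl 3-oxoalk-4-ynoates to 6-substituted 4-hydroxy-2-pyranones. Ring D is the only ring closed, its mode of closure is 6-endo-dig, and no stereocenter is formed. The selectivity needed is 6-endo over 5-exo attack of the same ester oxygen on the alkyne carbon next to the ketone; the ynone polarisation makes the remote carbon the electrophile, and the 5-exo product would be a strained alkylidene furanone. The tert-butyl group makes the closure irreversible, because it can leave as an alkene where a methyl or ethyl group could not. The medium is neutral to weakly acidic, so the aryl-CH2-ynone unit and ring B should survive, and ring C could reach the activated carbon only through a four-membered ring, which rules out hydroarylation.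

Step 12
Reactants: 16 2-{2-[(4-hydroxy-2-oxo-2H-pyran-6-yl)methyl]-4,6-dimethoxyphenyl}-7-methoxy-5-methyl-4H-chromen-4-one
Product: 17 2-{2,4-dihydroxy-6-[(4-hydroxy-2-oxo-2H-pyran-6-yl)methyl]phenyl}-7-hydroxy-5-methyl-4H-chromen-4-one
Conditions: BBr3 (8 equiv), CH2Cl2, -78 °C to rt; then H2O
Reagents that add atoms: none
Why: Lewis acid cleavage of aryl methyl ethers (boron coordinates each ether oxygen, bromide removes the methyl group by SN2); excess reagent allows for the equivalents bound by the chromone carbonyl and the pyranone OH, and rings B and D hold no alkyl ether and should come through unchanged after hydrolysis of the aryl borates.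

## Compound list

1 | (3,5-dimethoxyphenyl)methanol | COc1cc(CO)cc(OC)c1 | starting material
2 | 1,3-dimethoxy-5-(methoxymethyl)benzene | COCc1cc(OC)cc(OC)c1 | intermediate
3 | 2,4-dimethoxy-6-(methoxymethyl)benzaldehyde | COCc1cc(OC)cc(OC)c1C=O | intermediate
4 | 1-(2,4-dihydroxy-6-methylphenyl)ethanone | CC(=O)c1c(C)cc(O)cc1O | starting material
5 | 1-(2-hydroxy-4-methoxy-6-methylphenyl)ethanone | CC(=O)c1c(C)cc(OC)cc1O | intermediate
6 | (2E)-3-[2,4-dimethoxy-6-(methoxymethyl)phenyl]-1-(2-hydroxy-4-methoxy-6-methylphenyl)prop-2-en-1-one | COCc1cc(OC)cc(OC)c1/C=C/C(=O)c1c(C)cc(OC)cc1O | intermediate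
7 | racemic 2-[2,4-dimethoxy-6-(methoxymethyl)phenyl]-7-methoxy-5-methyl-2,3-dihydro-4H-chromen-4-one | COCc1cc(OC)cc(OC)c1C1CC(=O)c2c(C)cc(OC)cc2O1 | intermediate
8 | 2-[2,4-dimethoxy-6-(methoxymethyl)phenyl]-7-methoxy-5-methyl-4H-chromen-4-one | COCc1cc(OC)cc(OC)c1-c1cc(=O)c2c(C)cc(OC)cc2o1 | intermediate
9 | 2-[2-(bromomethyl)-4,6-dimethoxyphenyl]-7-methoxy-5-methyl-4H-chromen-4-one | BrCc1cc(OC)cc(OC)c1-c1cc(=O)c2c(C)cc(OC)cc2o1 | intermediate
10 | tert-butyl acetate | CC(=O)OC(C)(C)C | starting material
11 | 3-(trimethylsilyl)prop-2-ynal | C[Si](C)(C)C#CC=O | starting material
12 | racemic tert-butyl 3-hydroxy-5-(trimethylsilyl)pent-4-ynoate | C[Si](C)(C)C#CC(O)CC(=O)OC(C)(C)C | intermediate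
13 | racemic tert-butyl 3-hydroxypent-4-ynoate | C#CC(O)CC(=O)OC(C)(C)C | intermediate
14 | racemic tert-butyl 6-[3,5-dimethoxy-2-(7-methoxy-5-methyl-4-oxo-4H-chromen-2-yl)phenyl]-3-hydroxyhex-4-ynoate | Cc1cc(OC)cc2oc(-c3c(OC)cc(OC)cc3CC#CC(O)CC(=O)OC(C)(C)C)cc(=O)c12 | intermediate
15 | tert-butyl 6-[3,5-dimethoxy-2-(7-methoxy-5-methyl-4-oxo-4H-chromen-2-yl)phenyl]-3-oxohex-4-ynoate | Cc1cc(OC)cc2oc(-c3c(OC)cc(OC)cc3CC#CC(=O)CC(=O)OC(C)(C)C)cc(=O)c12 | intermediate
16 | 2-{2-[(4-hydroxy-2-oxo-2H-pyran-6-yl)methyl]-4,6-dimethoxyphenyl}-7-methoxy-5-methyl-4H-chromen-4-one | Cc1cc(OC)cc2oc(-c3c(OC)cc(OC)cc3Cc3cc(O)cc(=O)o3)cc(=O)c12 | intermediate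
17 | 2-{2,4-dihydroxy-6-[(4-hydroxy-2-oxo-2H-pyran-6-yl)methyl]phenyl}-7-hydroxy-5-methyl-4H-chromen-4-one | Cc1cc(O)cc2oc(-c3c(O)cc(O)cc3Cc3cc(O)cc(=O)o3)cc(=O)c12 | target

## Step count and least certain steps

Total steps: 12. Longest linear sequence: 9 steps (steps 1, 2, 4, 5, 6, 9, 10, 11 and 12, from 1 to 17).

Step 11 (key step). Most likely to go wrong: isomerisation of the skipped aryl-CH2-ynone unit to the conjugated allenone before the gold complex engages the alkyne, because that CH2 is acidified by both ring C and the ynone. Further risks are loss of the tert-butyl group in the acidic medium before ring closure (the resulting beta-keto acid would decarboxylate), partial 5-exo closure, and slowing of the catalyst by coordination to the ring B carbonyl. Fallback, from 15 back to 16, without gold: conjugate addition of diethylamine to the ynone (CH2Cl2, 0 °C) should give the enaminone tert-butyl (4E)-5-(diethylamino)-6-[3,5-dimethoxy-2-(7-methoxy-5-methyl-4-oxo-4H-chromen-2-yl)phenyl]-3-oxohex-4-enoate F1. Mild aqueous acid (AcOH/H2O/THF) would hydrolyse it to the diketo ester tert-butyl 6-[3,5-dimethoxy-2-(7-methoxy-5-methyl-4-oxo-4H-chromen-2-yl)phenyl]-3,5-dioxohexanoate F2. Trifluoroacetic acid with trifluoroacetic anhydride in CH2Cl2 would then close the lactone with loss of the tert-butyl group and give 16. Both operations are known reaction types (amine addition to ynones; acid lactonisation of tert-butyl 3,5-dioxoalkanoates to 4-hydroxy-2-pyranones).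

Step 9. Most likely to go wrong: base-promoted propargyl-to-allene isomerisation of the product, oxidative homocoupling of the copper acetylide of 13 if air enters, and slow substitution at the hindered benzylic carbon that lets hydrolysis or O-alkylation compete. Fallback, from 9 and 13 back to 14, without base: heating 13 with Bu3SnOMe should give the alkynylstannane racemic tert-butyl 3-hydroxy-5-(tributylstannyl)pent-4-ynoate F3, and Stille coupling of F3 with 9 using Pd(PPh3)4 (zerovalent palladium) in toluene at 80 °C would give 14 under neutral conditions.

Step 6. Most likely to go wrong: the strong acid generates a benzylic electrophile beside an electron-rich ring C, so Friedel-Crafts benzylation of a second molecule (oligomerisation) and partial cleavage of aryl methyl ethers on long exposure are the processes to fear. Fallback, from 8 back to 14, bypassing 9: BCl3 in CH2Cl2 at -78 to 0 °C should cleave the benzylic ether without protic acid and give the less reactive chloride 2-[2-(chloromethyl)-4,6-dimethoxyphenyl]-7-methoxy-5-methyl-4H-chromen-4-one F4. F4 would then be coupled with 13 by palladium-catalysed alkynylation of the benzylic chloride (PdCl2(MeCN)2 as a divalent palladium precatalyst reduced in the flask to zerovalent palladium, XPhos, Cs2CO3, MeCN, 65 °C) to give 14.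

Step 10. Most likely to go wrong: over-oxidation at the C2 methylene once the beta-keto ester has formed, and isomerisation of the newly acidified aryl-CH2-ynone unit during basic work-up or on silica. Fallback, from 9 back to 15, without an oxidant touching the active methylene: coupling of 9 with prop-2-yn-1-ol under the conditions of step 9 should give the propargylic alcohol 2-[2-(4-hydroxybut-2-yn-1-yl)-4,6-dimethoxyphenyl]-7-methoxy-5-methyl-4H-chromen-4-one F5. MnO2 in CH2Cl2 would oxidise it to the ynal 4-[3,5-dimethoxy-2-(7-methoxy-5-methyl-4-oxo-4H-chromen-2-yl)phenyl]but-2-ynal F6. Roskamp homologation of F6 with tert-butyl diazoacetate and catalytic SnCl2 in CH2Cl2 would give 15 directly at the ketone oxidation level.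

Step 4. Most likely to go wrong: incomplete condensation, because the aldehyde is electron-rich and flanked by two ortho substituents and the ketone is flanked by two as well; long exposure to hydroxide then allows Cannizzaro disproportionation of 3. Fallback, from 3 and 5 back to 6, by a directed aldol reaction: the dianion of 5 (LiN(iPr)2, 2.2 equiv, THF, -78 °C) would add to 3 and give, after a cold quench, the aldol racemic 3-[2,4-dimethoxy-6-(methoxymethyl)phenyl]-3-hydroxy-1-(2-hydroxy-4-methoxy-6-methylphenyl)propan-1-one F7. Dehydration with p-toluenesulfonic acid in toluene at 80 °C would then give 6.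

## Further compounds

F1 | step 11 | tert-butyl (4E)-5-(diethylamino)-6-[3,5-dimethoxy-2-(7-methoxy-5-methyl-4-oxo-4H-chromen-2-yl)phenyl]-3-oxohex-4-enoate | CCN(CC)/C(Cc1cc(OC)cc(OC)c1-c1cc(=O)c2c(C)cc(OC)cc2o1)=C/C(=O)CC(=O)OC(C)(C)C
F2 | step 11 | tert-butyl 6-[3,5-dimethoxy-2-(7-methoxy-5-methyl-4-oxo-4H-chromen-2-yl)phenyl]-3,5-dioxohexanoate | Cc1cc(OC)cc2oc(-c3c(OC)cc(OC)cc3CC(=O)CC(=O)CC(=O)OC(C)(C)C)cc(=O)c12
F3 | step 9 | racemic tert-butyl 3-hydroxy-5-(tributylstannyl)pent-4-ynoate | CCCC[Sn](CCCC)(CCCC)C#CC(O)CC(=O)OC(C)(C)C
F4 | step 6 | 2-[2-(chloromethyl)-4,6-dimethoxyphenyl]-7-methoxy-5-methyl-4H-chromen-4-one | ClCc1cc(OC)cc(OC)c1-c1cc(=O)c2c(C)cc(OC)cc2o1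
F5 | step 10 | 2-[2-(4-hydroxybut-2-yn-1-yl)-4,6-dimethoxyphenyl]-7-methoxy-5-methyl-4H-chromen-4-one | OCC#CCc1cc(OC)cc(OC)c1-c1cc(=O)c2c(C)cc(OC)cc2o1
F6 | step 10 | 4-[3,5-dimethoxy-2-(7-methoxy-5-methyl-4-oxo-4H-chromen-2-yl)phenyl]but-2-ynal | O=CC#CCc1cc(OC)cc(OC)c1-c1cc(=O)c2c(C)cc(OC)cc2o1
F7 | step 4 | racemic 3-[2,4-dimethoxy-6-(methoxymethyl)phenyl]-3-hydroxy-1-(2-hydroxy-4-methoxy-6-methylphenyl)propan-1-one | COCc1cc(OC)cc(OC)c1C(O)CC(=O)c1c(C)cc(OC)cc1O
A1 | alternative 1 | [3,5-dimethoxy-2-(7-methoxy-5-methyl-4-oxo-4H-chromen-2-yl)phenyl]acetaldehyde | Cc1cc(OC)cc2oc(-c3c(OC)cc(OC)cc3CC=O)cc(=O)c12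
A2 | alternative 1 | 1,3-dimethoxy-1-(trimethylsilyloxy)buta-1,3-diene | C=C(OC)C=C(OC)O[Si](C)(C)C
A3 | alternative 1 | racemic 2-{2-[(4-methoxy-6-oxo-3,6-dihydro-2H-pyran-2-yl)methyl]-4,6-dimethoxyphenyl}-7-methoxy-5-methyl-4H-chromen-4-one | Cc1cc(OC)cc2oc(-c3c(OC)cc(OC)cc3CC3CC(OC)=CC(=O)O3)cc(=O)c12
A4 | alternative 2 | [6-{2,4-dimethoxy-6-[(4-methoxy-2-oxo-2H-pyran-6-yl)methyl]phenyl}-4-oxo-3-(prop-1-en-2-yl)-4H-pyran-2-yl]acetic acid | CC(=C)c1c(CC(=O)O)oc(-c2c(OC)cc(OC)cc2Cc2cc(OC)cc(=O)o2)cc1=O
A5 | alternative 2 | 6-{2,4-dimethoxy-6-[(4-methoxy-2-oxo-2H-pyran-6-yl)methyl]phenyl}-2-(2-oxoethenyl)-3-(prop-1-en-2-yl)-4H-pyran-4-one | CC(=C)c1c(C=C=O)oc(-c2c(OC)cc(OC)cc2Cc2cc(OC)cc(=O)o2)cc1=O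
A6 | alternative 2 | 2-{2,4-dimethoxy-6-[(4-methoxy-2-oxo-2H-pyran-6-yl)methyl]phenyl}-5-methyl-4-oxo-4H-chromen-7-yl acetate | CC(=O)Oc1cc(C)c2c(c1)oc(-c1c(OC)cc(OC)cc1Cc1cc(OC)cc(=O)o1)cc2=O
A7 | alternative 3 | 4-hydroxy-6-[7-(7-methoxy-5-methyl-4-oxo-4H-chromen-2-yl)-2,4,6-trioxoheptyl]-2H-pyran-2-one | Cc1cc(OC)cc2oc(CC(=O)CC(=O)CC(=O)Cc3cc(O)cc(=O)o3)cc(=O)c12
A8 | alternative 3 | 2-{2,4-dihydroxy-6-[(4-hydroxy-2-oxo-2H-pyran-6-yl)methyl]phenyl}-7-methoxy-5-methyl-4H-chromen-4-one | Cc1cc(OC)cc2oc(-c3c(O)cc(O)cc3Cc3cc(O)cc(=O)o3)cc(=O)c12
A9 | alternative 3 | 6-{2,4-dihydroxy-6-[(7-methoxy-5-methyl-4-oxo-4H-chromen-2-yl)methyl]phenyl}-4-hydroxy-2H-pyran-2-one | Cc1cc(OC)cc2oc(Cc3cc(O)cc(O)c3-c3cc(O)cc(=O)o3)cc(=O)c12
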